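## Structural features

The target is a pentacyclic C30 skeleton carrying one methyl ether. Rings A (a3, a4, a5, a6, a8, a33), B (a6, a8, a9, a10, a11, a32) and C (a11, a13, a14, a30, a31, a32) are angularly fused six-membered rings; ring D (a14, a16, a17, a18, a26, a28, a30) is seven-membered and ring E (a18, a19, a22, a24, a25, a26) is six-membered. A/B and B/C are both cis-fused and syn to each other, so the a6 and a11 methyl groups and the a8 and a32 hydrogens share one face of ring B (a strained cis-syn-cis array). C/D is trans-fused (a14-OH on the methyl face, a30-H opposite) and D/E is cis-fused (a26-CH3 and a18-H cis). There are ten stereocentres (a3, a6, a8, a11, a14, a18, a22, a26, a30, a32), most of them adjacent or 1,3-related through the quaternary carbons a6, a11, a26 and the gem-dimethyl carbons a33 and a19. The fragile motif is the tertiary β-hydroxy ketone a14(OH)–a30(H)–a28(=O), which can dehydrate, cleave by retro-aldol or epimerise at a30; the a28 carbonyl is buried between quaternary a26 and a30. The real difficulty is twofold: the contra-thermodynamic all-cis ring B, and a seven-membered ring whose ketone sits on the quaternary carbon of a cis ring fusion. The key step uses the 1,5-relationship that appears once a16 is drawn as a carbonyl: the a18–a26 edge of ring E is the cis edge of a cyclobutane inserted into the a17–a28 bond of a cyclopentane-1,3-dione fused to ring C at a14–a30.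

## Logic of the disconnections

**40 to 39.** No skeletal bond is cut; the a22 carbinol is traced back to a ketone. This lets ring E enter as an achiral ketal alkene. The forward step must deliver hydride from the α face of ring E and leave the buried a28 ketone alone.

**39 to 35 (through 38, 37, 36).** The a16 oxygen is put back and the silyl ether and ketal are restored. This reveals the 1,5-diketone a16/a28 that a retro-aldol leaves behind. The forward steps must enolise a16 toward a17 only and must not expel the a14 silyloxy group, which is β to a28.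

**35 to 27 + 32 (key).** The a26–a28 and a17–a18 bonds are cut and a17–a28 is reconnected. Quaternary a26 next to a ketone in a seven-membered ring is poorly served by enolate chemistry but well served by a radical pair. The cut removes ring D and two stereocentres and splits the molecule into a tetracyclic half and a C11 alkene. The forward step needs head-to-tail regiochemistry, attack on the enone face away from the silyl ether, and an anti arrangement of ring E.

**27 to 25 (through 26).** The enol ester C–O bond and then a17–a28 are cut (Claisen). This opens the five-membered ring to a methyl ketone and an ester. Forward, the methyl ketone enolate must outrun ester enolisation, and O-acylation must occur on the oxygen remote from the silyloxy carbon a14.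

**25 to 19 (through 24, 23, 22, 21, 20).** Oxidation level at a28 is adjusted and a14–a16 is cut (acetyl anion plus ketone). The a28 carbon is carried as a benzyloxymethyl group rather than an ester. A β-keto ester would simply be deprotonated by the acyl-anion reagent; this is the point where the design of the precursor synthesis is changed. The forward addition must come equatorially, anti to the axial a11 methyl group.

**19 to 18.** The a28–a30 bond is cut (enolate alkylation). Forward, deprotonation must occur at a30 and not at the neopentylic a13.

**18 to 17.** The a11–CH3 bond is cut (conjugate addition). This removes a quaternary stereocentre. Forward, methyl must add cis to a32-H.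

**17 to 13 + 14.** The a30–a31 bond and the a11=a13 double bond are cut (Michael addition and aldol condensation). Ring C is removed. Forward, a32 must end with its hydrogen on the methyl face.

**13 to 9 (through 12, 11, 10).** Functional groups are transposed (a11 carbonyl from allylic oxidation), the ether is cut, and the a3 carbinol is traced back to a ketone. The reagent-controlled reduction of racemic 9 is also the resolution.

**9 to 5 + 6 (through 8, 7).** The a32=a31 double bond is cut (methylenation), then a5–a6 and a8–a33 (Diels–Alder). Ring A and the cis A/B fusion go in one step. Forward, a hindered diene and a hindered dienophile must combine with the gem-dimethyl terminus on the β-carbon a8.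

**5 to 1 (through 4, 3, 2).** The silyl dienol ether is cut at O–Si and the vinyl ketone at its methylene carbon (Mannich methylenation).

**32 to 28 (through 31, 30, 29).** The ketal, the two a19 methyl groups and the aromatic ring are traced back. Forward, double alkylation must occur at the doubly activated carbon between carbonyl and alkene.

## Other disconnections considered

**Alternative 1:** The cut runs through ring E at a19–a18 and a25–a26. The forward step is the AlBr3/AlMe3-promoted Diels–Alder addition of diene 5 to the methyl-bearing enone double bond of the cross-conjugated cycloheptadienone A2, giving the cis D/E bicycle A1.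
- In favour: the addition is thermal and suprafacial, so the a18/a26 cis fusion is guaranteed. The silyloxy group fixes the regiochemistry as in step 3. Quaternary a26, the a19 gem-dimethyl group and the a22 oxygen arrive together, with no photochemistry and no labile enol ester.
- Against: A1 is racemic and holds none of the western stereocentres. Rings C, B and A would have to be grown from the a14/a30 vinylogous ester of a mobile seven-membered ring. The a14 carbinol, the trans C/D fusion and the all-cis ring B would then be set late, linearly and remote from a18/a26.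
- Comparison: on structure both plans make ring E bonds and the cis D/E fusion. On mechanism the alternative is the equal or the better (concerted addition against a triplet diradical). On step economy the key steps are equal (two bonds, two stereocentres), but the chosen plan joins two finished halves and should have the shorter linear sequence.

**Alternative 2:** The cut is at a5–a6, with a3–a11 reconnected. The forward step is the anionic oxy-Cope rearrangement (KH, 18-crown-6) of the bicyclo[2.2.2]octenol A4 to the enolate of the cis octalone A3.
- In favour: the bicyclic frame transmits stereochemistry completely, giving the cis A/B fusion with quaternary a6. The a3 ketone and the ring B alkene are differentiated from the start; this is better than the chosen plan, which has to mask the a3 oxygen while a32 is processed.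
- Against: it solves only what the single Diels–Alder of step 3 solves. A4 itself needs a cycloaddition and a face-selective vinyl addition. A3 offers only the unactivated a11=a32 alkene as a handle for ring C, so two C–C bonds and two stereocentres would have to be installed without a carbonyl at a32 or a11.
- Comparison: equal on A/B stereocontrol, better on differentiation of the oxygen functions, worse on step economy, and silent on rings D and E.

**Alternative 3:** The cuts are a6–a8 and a11–a32. The forward step is the thermal transannular Diels–Alder reaction of the 14-membered E,E,Z-triene A6 to the tricyclic ketone A5.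
- In favour: one step closes rings A, B and C and sets all four stereocentres of ring B. The E,E diene and Z dienophile geometry translates directly into the all-cis array, and the a3 stereocentre of A6 can relay absolute configuration without a resolution. On the reliability of ring B stereochemistry it is better than the chosen plan, which sets a32 and a11 in two substrate-controlled steps (8 and 9) resting on a conformational model.
- Against: A6 needs a macrocyclisation and control of two trisubstituted alkene geometries. The diene terminus a11 is fully substituted and the dienophile is unactivated, so forcing temperatures are expected. The facial sense relative to a3 is not guaranteed. A5 is only 18 with one extra alkene, so rings D and E remain.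
- Comparison: structurally A5 maps onto 18. Mechanistically the pericyclic step is more economical in stereochemistry. In step count the chosen route reaches 18 in nine steps from commercial materials, which the macrocycle alone should exceed.

Key step: step 20

Remark: aN labels follow the target SMILES; β is the face of rings A–C carrying the a6 and a11 methyl groups; 7–9 are racemic (the enantiomer carried on is drawn); ring B arguments assume the cis-decalin conformer with the gem-dimethyl carbon a33 equatorial and a5 axial on ring B (conformer Q), which leaves the β face convex; the structures of 27, 32 and 35 drawn here agree atom by atom with 40 and need no correction.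

## Route

Step 1
Reactants: 1 3-methylbutan-2-one
Product: 4 4-methylpent-1-en-3-one, via Mannich base 2 (not isolated), via ammonium iodide 3 (not isolated)
Conditions: LiN(i-Pr)2, THF, −78 °C; CH2=NMe2 iodide, −78 → 0 °C; MeI, Et2O, rt; aq NaHCO3, CH2Cl2, rt
Reagents that add atoms: N,N-dimethylmethyleneiminium iodide, C=[N+](C)C.[I-]
Why: Kinetic deprotonation at the methyl group, Mannich reaction with the preformed iminium salt, quaternisation and E1cB elimination are the standard α-methylenation of a methyl ketone; the isopropyl side is not touched.

Step 2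
Reactants: 4 4-methylpent-1-en-3-one
Product: 5 tert-butyldimethyl[(4-methylpenta-1,3-dien-3-yl)oxy]silane
Conditions: t-BuMe2SiOTf, Et3N, Et2O, 0 °C
Reagents that add atoms: tert-butyldimethylsilyl triflate, CC(C)(C)[Si](C)(C)OS(=O)(=O)C(F)(F)F
Why: Soft enolisation of the enone; the isopropyl C–H is the only α-hydrogen, so the 2-silyloxydiene with the dimethyl-substituted terminus forms.

Step 3
Reactants: 5 silyloxydiene; 6 2-methylcyclohex-2-en-1-one
Product: 7 rac-cis-decalone silyl enol ether (a32 ketone)
Conditions: AlBr3/AlMe3 (10:1, 0.2 equiv), toluene/CH2Cl2, −5 °C → rt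
Reagents that add atoms: none
Why: Mixed-Lewis-acid Diels–Alder reaction of a hindered 2-silyloxydiene with a 2-substituted cyclohexenone; the nucleophilic terminus a33 bonds to the β-carbon a8 and a5 to a6, and suprafacial addition sets a6-CH3 and a8-H cis (racemic).

Step 4
Reactants: 7 rac-cis-decalone silyl enol ether
Product: 9 rac-methylidene ketone (a3 ketone and a32=CH2), via silyl enol ether 8 (not isolated)
Conditions: Ph3PCH3Br, KN(SiMe3)2, toluene, 0 → 80 °C; then Bu4NF, AcOH, THF, 0 °C
Reagents that add atoms: methyltriphenylphosphonium bromide, C[P+](c1ccccc1)(c1ccccc1)c1ccccc1.[Br-]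
Why: Wittig methylenation of a ketone with one neopentylic flank, run alkoxide-free so the silyl enol ether survives until buffered fluoride unveils the a3 ketone; the two oxygens of the adduct are thereby differentiated.

Step 5
Reactants: 9 rac-methylidene ketone
Product: 10 (a3 S)-alcohol with OH β and cis A/B (single enantiomer)
Conditions: (R)-1-methyl-3,3-diphenyltetrahydro-1H,3H-pyrrolo[1,2-c][1,3,2]oxazaborole (0.5 equiv), catecholborane, toluene, −78 °C; chromatography
Reagents that add atoms: none
Why: Corey–Bakshi–Shibata reduction, with the quaternary a33 side as the large group, should give the (S)-carbinol from both enantiomers of 9; the wanted enantiomer becomes the cis alcohol 10 and the other a separable diastereomer, so one step sets a3 and resolves. Catecholborane at −78 °C spares the hindered alkene.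

Step 6
Reactants: 10 (a3 S)-alcohol
Product: 11 methyl ether
Conditions: NaH, MeI, DMF, 0 °C → rt
Reagents that add atoms: iodomethane, CI
Why: Williamson etherification of a secondary alkoxide; no stereocentre is touched.

Step 7
Reactants: 11 methyl ether
Product: 13 α-methylidene ketone (a11 C=O and a32=CH2), via allylic alcohol 12 (not isolated)
Conditions: SeO2 (0.5 equiv), t-BuOOH, CH2Cl2, rt; then Dess–Martin periodinane, NaHCO3, CH2Cl2, 0 °C
Reagents that add atoms: tert-butyl hydroperoxide, CC(C)(C)OO
Why: Ene reaction and [2,3] shift of the exocyclic alkene oxidise the only allylic C–H position (a11, since a6 is quaternary) with the double bond returning to a32=a31; oxidation of the crude alcohol gives the enone and completes the 1,2-transposition of the carbonyl.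

Step 8
Reactants: 13 α-methylidene ketone; 14 methyl acetoacetate
Product: 17 tricyclic enone (a14 C=O and a13=a11), via Michael adduct 15 (not isolated), via diketone 16 (not isolated)
Conditions: NaOMe (0.1 equiv), MeOH, 0 °C → rt; then 2 M KOH, MeOH/H2O, reflux
Reagents that add atoms: none
Why: Robinson-type annulation onto an α-methylene ketone (Michael addition at a31, ester hydrolysis and decarboxylation, aldol condensation of the methyl ketone onto a11) places the ring C carbonyl at a14. The epimerisable a32 should settle with a31 equatorial on ring B of conformer Q, that is a32-H on the β face.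

Step 9
Reactants: 17 tricyclic enone
Product: 18 tricyclic ketone (a14 C=O; cis-syn-cis A/B/C)
Conditions: Me2CuLi, BF3·OEt2, Et2O, −78 → −20 °C; aq NH4Cl
Reagents that add atoms: lithium dimethylcuprate, [Li+].C[Cu-]C
Why: Conjugate addition of a methyl cuprate to an octalone gives the cis-fused ring junction; methyl enters a11 from the convex β face, anti to the pseudo-axial a32–a6 bond and away from the axial a5 methylene, so a11-CH3 and a32-H are cis.

Step 10
Reactants: 18 tricyclic ketone
Product: 19 a30-benzyloxymethyl ketone
Conditions: LiN(i-Pr)2, THF, −78 °C; BnOCH2Cl, DMPU, −78 → −30 °C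
Reagents that add atoms: benzyl chloromethyl ether, ClCOCc1ccccc1
Why: Kinetic enolisation occurs at a30 rather than at the neopentylic a13, and alkylation installs the a28 carbon in a form that is not acidic. The α-axial position on a30 clashes with the axial a32–a6 bond, so the substituent ends equatorial (β) directly or on equilibration.

Step 11
Reactants: 19 a30-benzyloxymethyl ketone
Product: 21 α-hydroxy methyl ketone (a14-OH β), via enol ether carbinol 20 (not isolated)
Conditions: CH2=C(OEt)Li (ethyl vinyl ether, t-BuLi, THF, −78 → 0 °C), CeCl3, THF, −78 °C; then 0.5 M HCl, THF, 0 °C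
Reagents that add atoms: ethyl vinyl ether, C=COCC; water, O
Why: 1,2-Addition of an acetyl-anion equivalent, with CeCl3 suppressing enolisation and loss of benzyloxide. Axial approach to a14 is blocked by the syn-axial a11 methyl group, so the nucleophile enters equatorially from the α side and the carbinol oxygen is left axial on the β face. Mild acid turns the enol ether into the methyl ketone.

Step 12
Reactants: 21 α-hydroxy methyl ketone
Product: 22 triethylsilyl ether
Conditions: Et3SiOTf, 2,6-lutidine, CH2Cl2, −20 → 0 °C
Reagents that add atoms: triethylsilyl triflate, CC[Si](CC)(CC)OS(=O)(=O)C(F)(F)F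
Why: Silyl triflate with a hindered base silylates the tertiary alcohol; the ether later blocks α-ketol and retro-aldol pathways and shields the β face of the enone.

Step 13
Reactants: 22 triethylsilyl ether
Product: 23 primary alcohol (a28 CH2OH)
Conditions: H2 (1 atm), Pd(OH)2/C, EtOAc, rt
Reagents that add atoms: none
Why: Hydrogenolysis of the benzyl ether; ketone, methyl ether and silyl ether are inert.

Step 14
Reactants: 23 primary alcohol
Product: 25 methyl ester (a28 CO2CH3), via carboxylic acid 24 (not isolated)
Conditions: TEMPO (cat.), NaOCl (cat.), NaClO2, MeCN, pH 6.7 phosphate buffer, 35 °C; then Me3SiCHN2, toluene/MeOH, 0 °C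
Reagents that add atoms: sodium chlorite, [Na+].[O-]Cl=O; trimethylsilyldiazomethane, C[Si](C)(C)C=[N+]=[N-]
Why: Nitroxyl/chlorite oxidation takes the primary alcohol to the acid at buffered pH, where the silyl ether is stable; diazoalkane esterification of the crude acid gives the ester needed for ring closure.

Step 15
Reactants: 25 methyl ester
Product: 26 fused 4-(triethylsilyloxy)cyclopentane-1,3-dione
Conditions: LiN(SiMe3)2 (2.2 equiv), THF, −78 → 0 °C; aq NH4Cl
Reagents that add atoms: none
Why: Intramolecular Claisen condensation (5-exo-trig): the methyl ketone is deprotonated before the hindered tertiary ester α-hydrogen, and the stable dione enolate drives the closure. With a16 and a28 both equatorial on ring C the new ring is trans-fused; the cis epimer would put a28 axial against the a32–a6 bond.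

Step 16
Reactants: 26 fused cyclopentane-1,3-dione
Product: 27 West enol acetate
Conditions: Ac2O, Et3N, DMAP (cat.), CH2Cl2, 0 °C
Reagents that add atoms: acetic anhydride, CC(=O)OC(C)=O
Why: O-Acylation of the dione enolate takes place on the a28 oxygen, which is remote from the quaternary silyloxy carbon a14; this leaves the a16 carbonyl as the enone carbonyl, the regiochemistry the ring expansion requires.

Step 17
Reactants: 28 4-methylanisole
Product: 30 4-methylcyclohex-3-en-1-one, via dihydroanisole 29 (not isolated)
Conditions: Li, NH3(l), THF, t-BuOH, −78 → −33 °C; then (CO2H)2, MeOH/H2O, rt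
Reagents that add atoms: water, O
Why: Birch reduction gives the 1-methoxy-1,4-diene and mild acid hydrolyses the enol ether without moving the remaining alkene into conjugation.

Step 18
Reactants: 30 4-methylcyclohex-3-en-1-one
Product: 31 2,2,4-trimethylcyclohex-3-en-1-one
Conditions: KOt-Bu (2.2 equiv), MeI (2.5 equiv), t-BuOH/THF, 0 °C → rt
Reagents that add atoms: iodomethane, CI
Why: The doubly activated carbon between carbonyl and alkene is deprotonated to the dienolate and alkylated at the α-carbon twice (deconjugative gem-dimethylation); the quaternary carbon then locks the alkene out of conjugation.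

Step 19
Reactants: 31 2,2,4-trimethylcyclohex-3-en-1-one
Product: 32 6,6,8-trimethyl-1,4-dioxaspiro[4.5]dec-7-ene
Conditions: (Me3SiOCH2)2, Me3SiOTf (cat.), CH2Cl2, −78 → −20 °C
Reagents that add atoms: 1,2-bis(trimethylsilyloxy)ethane, C[Si](C)(C)OCCO[Si](C)(C)C
Why: Aprotic silyl-transfer ketalisation protects the hindered ketone without acid strong enough to move the trisubstituted alkene; the product is achiral, so no diastereomers arise in the key step.

Step 20
Reactants: 27 West enol acetate; 32 ring E alkene
Product: 35 pentacyclic diketone (a16 and a28 ketones), via cyclobutane photoadduct 33 (not isolated), via cyclobutanol 34 (not isolated)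
Conditions: hν (Hg lamp, Pyrex filter, λ > 300 nm), 32 (10 equiv), CH2Cl2, −40 °C; concentrate; K2CO3, MeOH, 0 °C → rt
Reagents that add atoms: none
Why: This is a de Mayo reaction: the triplet vinylogous ester bonds through a17 to the less substituted alkene carbon a18, and the resulting 1,4-diradical (tertiary a26, tertiary α-acetoxy a28) closes a26–a28 by radical combination; the closest known reaction type is the photocycloaddition of cyclic 1,3-diketone enol esters to alkenes followed by retro-aldol fragmentation. Head-to-tail regiochemistry follows from the more stable diradical and the donor character of a26. The four-membered ring of 33 is cis-fused to ring E, which fixes a18-H and a26-CH3 cis; these are the two new stereocentres, while the a17 and a28 centres of 33 are erased afterwards. Their absolute sense comes from attack on the α face of the enone, where only a30-H projects (the β face carries the axial silyl ether on a14 and the a30–a31 bond), combined with the anti placement of ring E away from the five-membered ring (cis-anti-cis). K2CO3 in CH3OH removes the acetate and cyclobutanolate 34 breaks the a17–a28 bond by retro-aldol under release of four-ring strain, so ring D is closed by a two-carbon expansion of the five-membered ring and not by a cyclisation. The silyl ether blocks retro-aldol loss of a14–a30, and any epimerisation at a30 returns a28 to the equatorial position on ring C, which is the trans C/D fusion. The step needs head-to-tail, α-face and anti selectivity; excess alkene and low temperature are meant to favour the ordered pathway.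

Step 21
Reactants: 35 pentacyclic diketone
Product: 36 enol triflate (a16(OTf)=a17)
Conditions: KN(SiMe3)2 (1.05 equiv), THF, −78 °C; PhNTf2, −78 → −40 °C
Reagents that add atoms: N-phenylbis(trifluoromethanesulfonimide), O=S(=O)(N(c1ccccc1)S(=O)(=O)C(F)(F)F)C(F)(F)F
Why: Kinetic deprotonation occurs at the a17 methylene of the less hindered a16 ketone; the only α-hydrogen of the a28 ketone is the shielded tertiary a30-H. O-Sulfonylation traps the enolate.

Step 22
Reactants: 36 enol triflate
Product: 37 a16=a17 alkene
Conditions: Pd(OAc)2 (cat.), PPh3, HCO2H, n-Bu3N, DMF, 60 °C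
Reagents that add atoms: none
Why: Zerovalent palladium inserts into the vinyl C–O bond and formate delivers hydride, replacing the triflate by hydrogen; ketone, ketal and silyl ether are inert.

Step 23
Reactants: 37 a16=a17 alkene
Product: 38 saturated ketone (a28 C=O)
Conditions: H2 (1 atm), Rh/Al2O3, EtOAc, rt
Reagents that add atoms: none
Why: Hydrogenation of the cis-disubstituted ring alkene completes the deoxygenation of a16; rhodium is chosen to avoid hydrogenolysis of the allylic silyl ether, and no stereocentre is created.

Step 24
Reactants: 38 saturated ketone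
Product: 39 hydroxy diketone (a14-OH; a22 and a28 ketones)
Conditions: 2 M HCl, THF, 0 °C → rt
Reagents that add atoms: water, O
Why: Dilute aqueous acid cleaves the triethylsilyl ether and the dioxolane together; the temperature is kept low so the tertiary β-hydroxy ketone does not dehydrate.

Step 25
Reactants: 39 hydroxy diketone
Product: 40 CNP0259231.1
Conditions: NaBH4, MeOH, −20 °C
Reagents that add atoms: none
Why: Hydride reduces the a22 ketone and not a28, which lies between quaternary a26 and tertiary a30. In either chair of the cis-fused ring E the α face is the open one (axial β approach meets the ring D bond on a18), so the hydroxyl ends β as in the target.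

## Compound list

1 | 3-methylbutan-2-one | CC(C)C(C)=O | starting material
2 | 1-(dimethylamino)-4-methylpentan-3-one (Mannich base) | CC(C)C(=O)CCN(C)C | intermediate (not isolated)
3 | trimethyl(4-methyl-3-oxopentyl)ammonium iodide | CC(C)C(=O)CC[N+](C)(C)C.[I-] | intermediate (not isolated)
4 | 4-methylpent-1-en-3-one | CC(C)C(=O)C=C | intermediate
5 | tert-butyldimethyl[(4-methylpenta-1,3-dien-3-yl)oxy]silane | CC(C)=C(O[Si](C)(C)C(C)(C)C)C=C | intermediate
6 | 2-methylcyclohex-2-en-1-one | CC1=CCCCC1=O | starting material
7 | rac-cis-6-(tert-butyldimethylsilyloxy)-5,5,8a-trimethyl-3,4,4a,5,8,8a-hexahydro-2H-naphthalen-1-one (a32 ketone; a6-CH3 and a8-H cis; racemic, enantiomer carried on is drawn) | CC(C)(C)[Si](C)(C)OC1=CC[C@@]2(C)[C@H](CCCC2=O)C1(C)C | intermediate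
8 | rac-silyl enol ether with a32=CH2 (methylenation product of 7; racemic) | CC(C)(C)[Si](C)(C)OC1=CC[C@@]2(C)[C@H](CCCC2=C)C1(C)C | intermediate (not isolated)
9 | rac-cis-1,1,4a-trimethyl-5-methylideneoctahydro-1H-naphthalen-2-one (a3 ketone, a32=CH2; racemic) | O=C1CC[C@@]2(C)[C@H](CCCC2=C)C1(C)C | intermediate
10 | cis-1,1,4a-trimethyl-5-methylidenedecahydronaphthalen-2-ol, a3 (S), OH β (cis to a6-CH3 and a8-H) | O[C@H]1CC[C@@]2(C)[C@H](CCCC2=C)C1(C)C | intermediate
11 | methyl ether of 10 (a3-OCH3 β) | CO[C@H]1CC[C@@]2(C)[C@H](CCCC2=C)C1(C)C | intermediate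
12 | allylic alcohol (a11-OH, both epimers; a32=CH2) | CO[C@H]1CC[C@@]2(C)[C@H](CCC(O)C2=C)C1(C)C | intermediate (not isolated)
13 | α-methylidene ketone (a11 C=O, a32=CH2) | CO[C@H]1CC[C@@]2(C)[C@H](CCC(=O)C2=C)C1(C)C | intermediate
14 | methyl acetoacetate (methyl 3-oxobutanoate) | COC(=O)CC(C)=O | starting material
15 | Michael adduct (a31 bonded to a30 of the acetoacetate; a30 epimers; a32-H β) | CO[C@H]1CC[C@@]2(C)[C@H](CCC(=O)[C@H]2CC(C(C)=O)C(=O)OC)C1(C)C | intermediate (not isolated)
16 | 1,5-diketone (a11 C=O; 3-oxobutyl chain on a32; a32-H β) | CO[C@H]1CC[C@@]2(C)[C@H](CCC(=O)[C@H]2CCC(C)=O)C1(C)C | intermediate (not isolated)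
17 | tricyclic enone (a14 C=O, a13=a11; a32-H β) | CO[C@H]1CC[C@@]2(C)[C@H](CCC3=CC(=O)CC[C@H]32)C1(C)C | intermediate
18 | tricyclic ketone (a14 C=O; a11-CH3 β; cis-syn-cis A/B/C) | CO[C@H]1CC[C@@]2(C)[C@H](CC[C@@]3(C)CC(=O)CC[C@H]32)C1(C)C | intermediate
19 | a30-(benzyloxymethyl) ketone (substituent β, equatorial) | CO[C@H]1CC[C@@]2(C)[C@H](CC[C@@]3(C)CC(=O)[C@H](COCc4ccccc4)C[C@H]32)C1(C)C | intermediate
20 | 1-ethoxyvinyl carbinol (a14-OH β) | CO[C@H]1CC[C@@]2(C)[C@H](CC[C@@]3(C)C[C@@](O)(C(=C)OCC)[C@H](COCc4ccccc4)C[C@H]32)C1(C)C | intermediate (not isolated)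
21 | α-hydroxy methyl ketone (a14-OH β, acetyl α) | CO[C@H]1CC[C@@]2(C)[C@H](CC[C@@]3(C)C[C@@](O)(C(C)=O)[C@H](COCc4ccccc4)C[C@H]32)C1(C)C | intermediate
22 | triethylsilyl ether of 21 | CO[C@H]1CC[C@@]2(C)[C@H](CC[C@@]3(C)C[C@@](O[Si](CC)(CC)CC)(C(C)=O)[C@H](COCc4ccccc4)C[C@H]32)C1(C)C | intermediate
23 | primary alcohol (a28 CH2OH) | CO[C@H]1CC[C@@]2(C)[C@H](CC[C@@]3(C)C[C@@](O[Si](CC)(CC)CC)(C(C)=O)[C@H](CO)C[C@H]32)C1(C)C | intermediate
24 | carboxylic acid (a28 CO2H) | CO[C@H]1CC[C@@]2(C)[C@H](CC[C@@]3(C)C[C@@](O[Si](CC)(CC)CC)(C(C)=O)[C@H](C(=O)O)C[C@H]32)C1(C)C | intermediate (not isolated)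
25 | methyl ester (a28 CO2CH3; acetyl on a14) | CO[C@H]1CC[C@@]2(C)[C@H](CC[C@@]3(C)C[C@@](O[Si](CC)(CC)CC)(C(C)=O)[C@H](C(=O)OC)C[C@H]32)C1(C)C | intermediate
26 | 4-(triethylsilyloxy)cyclopentane-1,3-dione trans-fused to ring C at a14–a30 (a16 and a28 ketones) | CO[C@H]1CC[C@@]2(C)[C@H](CC[C@@]3(C)C[C@@]4(O[Si](CC)(CC)CC)C(=O)CC(=O)[C@@H]4C[C@H]32)C1(C)C | intermediate
27 | West enol acetate (a28 acetoxy, a16 carbonyl, a14 triethylsilyl ether) | CO[C@H]1CC[C@@]2(C)[C@H](CC[C@@]3(C)C[C@@]4(O[Si](CC)(CC)CC)C(=O)C=C(OC(C)=O)[C@@H]4C[C@H]32)C1(C)C | intermediate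
28 | 4-methylanisole | COc1ccc(C)cc1 | starting material
29 | 1-methoxy-4-methylcyclohexa-1,4-diene | COC1=CCC(C)=CC1 | intermediate (not isolated)
30 | 4-methylcyclohex-3-en-1-one | CC1=CCC(=O)CC1 | intermediate
31 | 2,2,4-trimethylcyclohex-3-en-1-one | CC1=CC(C)(C)C(=O)CC1 | intermediate
32 | 6,6,8-trimethyl-1,4-dioxaspiro[4.5]dec-7-ene | CC1=CC(C)(C)C2(CC1)OCCO2 | intermediate
33 | cyclobutane photoadduct (a17–a18 and a26–a28 bonds; cis-anti-cis; a28 acetoxy) | CO[C@H]1CC[C@@]2(C)[C@H](CC[C@@]3(C)C[C@@]4(O[Si](CC)(CC)CC)C(=O)[C@H]6[C@@H]5C(C)(C)C7(OCCO7)CC[C@]5(C)[C@@]6(OC(C)=O)[C@@H]4C[C@H]32)C1(C)C | intermediate (not isolated)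
34 | cyclobutanol (acetate of 33 cleaved) | CO[C@H]1CC[C@@]2(C)[C@H](CC[C@@]3(C)C[C@@]4(O[Si](CC)(CC)CC)C(=O)[C@H]6[C@@H]5C(C)(C)C7(OCCO7)CC[C@]5(C)[C@@]6(O)[C@@H]4C[C@H]32)C1(C)C | intermediate (not isolated)
35 | pentacyclic diketone (a16 and a28 ketones, a14 silyl ether, a22 ketal) | CO[C@H]1CC[C@@]2(C)[C@H](CC[C@@]3(C)C[C@@]4(O[Si](CC)(CC)CC)C(=O)C[C@@H]5C(C)(C)C7(OCCO7)CC[C@]5(C)C(=O)[C@@H]4C[C@H]32)C1(C)C | intermediate
36 | enol triflate (a16(OTf)=a17) | CO[C@H]1CC[C@@]2(C)[C@H](CC[C@@]3(C)C[C@@]4(O[Si](CC)(CC)CC)C(OS(=O)(=O)C(F)(F)F)=C[C@@H]5C(C)(C)C7(OCCO7)CC[C@]5(C)C(=O)[C@@H]4C[C@H]32)C1(C)C | intermediate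
37 | a16=a17 alkene | CO[C@H]1CC[C@@]2(C)[C@H](CC[C@@]3(C)C[C@@]4(O[Si](CC)(CC)CC)C=C[C@@H]5C(C)(C)C7(OCCO7)CC[C@]5(C)C(=O)[C@@H]4C[C@H]32)C1(C)C | intermediate
38 | saturated ketone (a28 C=O; a14 silyl ether; a22 ketal) | CO[C@H]1CC[C@@]2(C)[C@H](CC[C@@]3(C)C[C@@]4(O[Si](CC)(CC)CC)CC[C@@H]5C(C)(C)C7(OCCO7)CC[C@]5(C)C(=O)[C@@H]4C[C@H]32)C1(C)C | intermediate
39 | hydroxy diketone (a14-OH; a22 and a28 ketones) | CO[C@H]1CC[C@@]2(C)[C@H](CC[C@@]3(C)C[C@@]4(O)CC[C@@H]5C(C)(C)C(=O)CC[C@]5(C)C(=O)[C@@H]4C[C@H]32)C1(C)C | intermediate
40 | CNP0259231.1 | CO[C@H]1CC[C@@]2(C)[C@H](CC[C@@]3(C)C[C@@]4(O)CC[C@@H]5C(C)(C)[C@H](O)CC[C@]5(C)C(=O)[C@@H]4C[C@H]32)C1(C)C | target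

## Step count and least certain steps

Total: 25 steps. Longest linear sequence: 22 steps (steps 1–16 and 20–25); the alkene branch (steps 17–19) has 3.

**Step 20 (key).** Most likely failure: slow first-bond formation at a18, which is shielded by the adjacent quaternary a19, so that enone decay, head-to-head bonding or β-face and syn approach compete; a second risk is E1cB loss of silyloxide from a14 during the carbonate treatment. Fallback, setting out from 27 and 30:
- Ketalisation of 30 under the conditions of step 19 gives 8-methyl-1,4-dioxaspiro[4.5]dec-7-ene F1, whose alkene carbon a18 is no longer neopentylic.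
- Irradiation of 27 with F1 and methanolysis as in step 20 should pass through the bisnor photoadduct F2 and the bisnor cyclobutanol F3 to the 19,19-bisnor diketone F4.
- Triflation, formate reduction and hydrogenation as in steps 21–23 would give the bisnor enol triflate F5, the bisnor alkene F6 and the bisnor saturated ketone F7.
- Pyridinium tosylate in wet acetone then frees the a22 ketone with the silyl ether intact, giving the bisnor diketone F8.
- KOt-Bu and MeI install both a19 methyl groups through the enolate that a cis ring fusion directs toward the ring-fusion side, giving the silyl-protected diketone F9.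
- Aqueous HCl removes the silyl group and the fallback rejoins the route at 39.

**Step 8.** Most likely failure: equilibration at a32 (α to the a11 ketone, later γ to the enone) under hot hydroxide toward a mixture or the epimer with a31 on the β face, if conformer Q is not as dominant as assumed. Fallback, from 13: conjugate addition of the dianion of dimethyl (2-oxopropyl)phosphonate (NaH, then n-BuLi, THF) and protonation at −78 °C should give the keto phosphonate F10 under kinetic control from the convex face. An intramolecular Horner–Wadsworth–Emmons reaction (K2CO3, 18-crown-6, toluene, rt) then closes ring C without strong aqueous base and rejoins the route at 17.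

**Step 5.** Most likely failure: incomplete reagent control for the enantiomer in which catalyst and substrate preferences oppose each other, which would lower the enantiomeric purity or the share of 10; hydroboration of the alkene is a lesser risk. Fallback, from 9: Li in NH3/t-BuOH reduces racemic 9 to racemic 10 (thermodynamic alcohol). Esterification with (S)-O-acetylmandelic acid (DCC, DMAP) gives diastereomeric esters that are separated; the one derived from 10 is the O-acetylmandelate F11. K2CO3 in CH3OH returns 10.

**Step 21.** Most likely failure: deprotonation at a30 instead of a17, followed by expulsion of the β-silyloxy group from a14, or unselective triflation. Fallback, from 35: NaBH4 with CeCl3 in CH3OH at −40 °C reduces the less hindered a16 ketone to the a16 alcohol F12 (both epimers). PhOC(S)Cl with pyridine and DMAP gives the phenyl thionocarbonate F13. Bu3SnH and AIBN in toluene at 80 °C (Barton–McCombie) then give 38, rejoining the route after step 23.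

## Further compounds

F1 | step 20 | 8-methyl-1,4-dioxaspiro[4.5]dec-7-ene | CC1=CCC2(CC1)OCCO2
F2 | step 20 | bisnor photoadduct (33 without the a19 methyl groups) | CO[C@H]1CC[C@@]2(C)[C@H](CC[C@@]3(C)C[C@@]4(O[Si](CC)(CC)CC)C(=O)[C@H]6[C@@H]5CC7(OCCO7)CC[C@]5(C)[C@@]6(OC(C)=O)[C@@H]4C[C@H]32)C1(C)C
F3 | step 20 | bisnor cyclobutanol (34 without the a19 methyl groups) | CO[C@H]1CC[C@@]2(C)[C@H](CC[C@@]3(C)C[C@@]4(O[Si](CC)(CC)CC)C(=O)[C@H]6[C@@H]5CC7(OCCO7)CC[C@]5(C)[C@@]6(O)[C@@H]4C[C@H]32)C1(C)C
F4 | step 20 | 19,19-bisnor diketone (35 without the a19 methyl groups) | CO[C@H]1CC[C@@]2(C)[C@H](CC[C@@]3(C)C[C@@]4(O[Si](CC)(CC)CC)C(=O)C[C@@H]5CC7(OCCO7)CC[C@]5(C)C(=O)[C@@H]4C[C@H]32)C1(C)C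
F5 | step 20 | bisnor enol triflate | CO[C@H]1CC[C@@]2(C)[C@H](CC[C@@]3(C)C[C@@]4(O[Si](CC)(CC)CC)C(OS(=O)(=O)C(F)(F)F)=C[C@@H]5CC7(OCCO7)CC[C@]5(C)C(=O)[C@@H]4C[C@H]32)C1(C)C
F6 | step 20 | bisnor a16=a17 alkene | CO[C@H]1CC[C@@]2(C)[C@H](CC[C@@]3(C)C[C@@]4(O[Si](CC)(CC)CC)C=C[C@@H]5CC7(OCCO7)CC[C@]5(C)C(=O)[C@@H]4C[C@H]32)C1(C)C
F7 | step 20 | bisnor saturated ketone (a22 ketal) | CO[C@H]1CC[C@@]2(C)[C@H](CC[C@@]3(C)C[C@@]4(O[Si](CC)(CC)CC)CC[C@@H]5CC7(OCCO7)CC[C@]5(C)C(=O)[C@@H]4C[C@H]32)C1(C)C
F8 | step 20 | bisnor diketone (a22 and a28 ketones, a14 silyl ether) | CO[C@H]1CC[C@@]2(C)[C@H](CC[C@@]3(C)C[C@@]4(O[Si](CC)(CC)CC)CC[C@@H]5CC(=O)CC[C@]5(C)C(=O)[C@@H]4C[C@H]32)C1(C)C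
F9 | step 20 | silyl-protected diketone (a19 gem-dimethyl, a22 and a28 ketones) | CO[C@H]1CC[C@@]2(C)[C@H](CC[C@@]3(C)C[C@@]4(O[Si](CC)(CC)CC)CC[C@@H]5C(C)(C)C(=O)CC[C@]5(C)C(=O)[C@@H]4C[C@H]32)C1(C)C
F10 | step 8 | keto phosphonate (a11 C=O; dimethyl 2-oxo-4-substituted-butylphosphonate chain on a32) | CO[C@H]1CC[C@@]2(C)[C@H](CCC(=O)[C@H]2CCC(=O)CP(=O)(OC)OC)C1(C)C
F11 | step 5 | (S)-O-acetylmandelate of 10 | CC(=O)O[C@H](C(=O)O[C@H]1CC[C@@]2(C)[C@H](CCCC2=C)C1(C)C)c1ccccc1
F12 | step 21 | a16 alcohol (both epimers at a16) | CO[C@H]1CC[C@@]2(C)[C@H](CC[C@@]3(C)C[C@@]4(O[Si](CC)(CC)CC)C(O)C[C@@H]5C(C)(C)C7(OCCO7)CC[C@]5(C)C(=O)[C@@H]4C[C@H]32)C1(C)C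
F13 | step 21 | a16 O-phenyl thionocarbonate | CO[C@H]1CC[C@@]2(C)[C@H](CC[C@@]3(C)C[C@@]4(O[Si](CC)(CC)CC)C(OC(=S)Oc6ccccc6)C[C@@H]5C(C)(C)C7(OCCO7)CC[C@]5(C)C(=O)[C@@H]4C[C@H]32)C1(C)C
A1 | alternative 1 | cis-fused D/E bicycle (vinylogous ester in ring D, silyl enol ether at a22) | COC1=CC(=O)[C@@]2(C)CC=C(O[Si](C)(C)C(C)(C)C)C(C)(C)[C@H]2CC1
A2 | alternative 1 | 6-methoxy-2-methylcyclohepta-2,6-dien-1-one | COC1=CC(=O)C(C)=CCC1
A3 | alternative 2 | cis-fused A/B octalone (a3 ketone, a11=a32 alkene) | O=C1CC[C@@]2(C)[C@H](CCC(C)=C2)C1(C)C
A4 | alternative 2 | 1,3,3,5-tetramethyl-2-vinylbicyclo[2.2.2]oct-5-en-2-ol (vinyl syn to the alkene bridge) | C=C[C@]1(O)C(C)(C)[C@H]2CC[C@]1(C)C=C2C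
A5 | alternative 3 | tricyclic A/B/C ketone with a9=a10 alkene | CO[C@H]1CC[C@@]2(C)[C@H](C=C[C@@]3(C)CC(=O)CC[C@H]32)C1(C)C
A6 | alternative 3 | 14-membered E,E,Z-trienone (a8=a9 E, a10=a11 E, a6=a32 Z; a14 ketone; a3 methoxy) | CO[C@H]1CC/C(C)=C\CCC(=O)C/C(C)=C/C=C/C1(C)C
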